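## Retrosynthetic overview

1. Target 17 ⇐ global desilylation of tris-silyl diester 16 ⇐ diol 12 + two equivalents of silyl-protected 4-hydroxybenzoic acid 15; 12 ⇐ one hydride reduction of trans diester 11 (C3 ester and cinnamate together); 11 ⇐ C3 epimerisation of cis ester 10.
2. Ring B (the dihydrofuran O1–C2–C3–C3a–C7a) is the only ring that is made, and it is closed last by forming C2–C3 in an enantioselective intramolecular C–H insertion of the dirhodium carbenoid from the achiral aryldiazoacetate 9; ring A (benzo ring) and ring C (guaiacyl ring) are bought as arenes.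
3. Enabling feature: C2 carries both O1 and ring C, so in the open benzyl aryl ether its C–H is benzylic, α-oxygenated and hydridic; C3 sits on C3a of ring A and bears the CH2O carbon, which at the ester level makes C3 a donor/acceptor carbene; the O1–C7a–C3a unit of ring A holds the two carbons in a 1,5-relationship.
4. 9 ⇐ aryl iodide 7 + ethyl diazoacetate (palladium-catalysed coupling); 7 ⇐ 5-iodovanillin + O-silyl vanillyl alcohol (Mitsunobu etherification), then Wittig olefination.

Key step: step 6

Assumption: the (R)-configured tert-leucinate dirhodium catalyst is taken, by analogy with this catalyst family on ortho-benzyloxy aryldiazoacetates, to give the 2S configuration; if the first run shows the opposite sense, the (S)-configured catalyst is used with no other change.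

## Route

Step 1
Reactants: 1 vanillin
Product: 2 3-methoxy-4-(triisopropylsilyloxy)benzaldehyde
Conditions: TIPSCl, imidazole, DMF, rt
Reagents that add atoms: triisopropylsilyl chloride, CC(C)[Si](Cl)(C(C)C)C(C)C
Why: Imidazole-promoted O-silylation of the phenol gives an aryl silyl ether that is robust to the mild bases used later and is cleaved by fluoride at the end.

Step 2
Reactants: 2 3-methoxy-4-(triisopropylsilyloxy)benzaldehyde
Product: 3 [3-methoxy-4-(triisopropylsilyloxy)phenyl]methanol
Conditions: NaBH4, MeOH–THF, 0 °C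
Reagents that add atoms: none
Why: Borohydride reduction of the aryl aldehyde to the benzylic alcohol should leave the hindered aryl silyl ether untouched at 0 °C.

Step 3
Reactants: 3 [3-methoxy-4-(triisopropylsilyloxy)phenyl]methanol; 4 5-iodovanillin (4-hydroxy-3-iodo-5-methoxybenzaldehyde)
Product: 5 3-iodo-5-methoxy-4-{[3-methoxy-4-(triisopropylsilyloxy)phenyl]methoxy}benzaldehyde
Conditions: PPh3, DIAD, THF, 0 °C → rt
Reagents that add atoms: none
Why: Mitsunobu etherification joins the acidic, aldehyde-activated phenol to the primary benzylic alcohol under neutral conditions that spare the silyl ether and the aldehyde.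

Step 4
Reactants: 5 the aldehyde from step 3; 6 ethyl (triphenylphosphoranylidene)acetate
Product: 7 ethyl (E)-3-(3-iodo-5-methoxy-4-{[3-methoxy-4-(triisopropylsilyloxy)phenyl]methoxy}phenyl)prop-2-enoate
Conditions: toluene, 80 °C
Reagents that add atoms: none
Why: Wittig olefination with a stabilised ylide should give the E-cinnamate under thermodynamic control of oxaphosphetane formation, and the aryl iodide is inert.

Step 5
Reactants: 7 the iodo cinnamate from step 4; 8 ethyl diazoacetate
Product: 9 ethyl (E)-3-[3-(1-diazo-2-ethoxy-2-oxoethyl)-5-methoxy-4-{[3-methoxy-4-(triisopropylsilyloxy)phenyl]methoxy}phenyl]prop-2-enoate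
Conditions: Pd(PPh3)4 (10 mol%), Ag2CO3 (0.5 equiv), Et3N, toluene, rt
Reagents that add atoms: none
Why: Oxidative addition of the aryl iodide to zerovalent palladium, transfer of the silver-activated diazoacetate carbon and reductive elimination should give the aryldiazoacetate with the diazo group intact at room temperature (palladium-catalysed cross-coupling of aryl iodides with diazoacetates), while the electron-poor disubstituted acrylate is too poor a Heck acceptor to compete.

Step 6
Reactants: 9 the aryldiazoacetate from step 5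
Product: 10 ethyl (2S,3R)-5-[(E)-3-ethoxy-3-oxoprop-1-enyl]-7-methoxy-2-[3-methoxy-4-(triisopropylsilyloxy)phenyl]-2,3-dihydrobenzofuran-3-carboxylate (2,3-cis)
Conditions: Rh2(R-PTTL)4 (PTTL = N-phthaloyl-tert-leucinate, 2 mol%), toluene, 4 Å MS, slow addition of 9, −78 → −40 °C
Reagents that add atoms: none
Why: The dirhodium tetracarboxylate (divalent rhodium) expels N2 from 9 to give an electrophilic donor/acceptor carbenoid at the future C3, which inserts in a concerted, asynchronous, hydride-transfer-like event into one of the two enantiotopic C–H bonds of the O–CH2–aryl group and so forms C2–C3. The closest known reaction type is the enantioselective intramolecular C–H insertion of ortho-benzyloxy aryldiazoacetates to cis-2-aryl-2,3-dihydrobenzofuran-3-carboxylates with N-phthaloyl amino acid dirhodium catalysts, which also has precedent with a methoxy group beside the ether oxygen. Ring B is closed as a five-membered ring by 1,5-insertion through a cyclic transition state made of C3, C3a, C7a, O1, C2 and the migrating hydrogen. C2 is set by the chiral carboxylate ligands, which choose which benzylic hydrogen is replaced (insertion with retention), and C3 comes out cis to C2 from the transition-state geometry and is corrected in step 7. The step needs chemoselectivity for this insertion over cyclopropanation, carbene dimerisation and insertion elsewhere. The substrate secures it because the reacting C–H is the only one in 1,5-position and is activated by O1 and by the para-silyloxy ring C, the acrylate alkene is electron-poor and trans-disubstituted, and slow addition keeps the diazo concentration low.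

Step 7
Reactants: 10 the cis ester from step 6
Product: 11 ethyl (2S,3S)-5-[(E)-3-ethoxy-3-oxoprop-1-enyl]-7-methoxy-2-[3-methoxy-4-(triisopropylsilyloxy)phenyl]-2,3-dihydrobenzofuran-3-carboxylate (2,3-trans)
Conditions: NaOEt (0.3 equiv), EtOH–THF, 0 °C → rt
Reagents that add atoms: none
Why: Reversible deprotonation at C3 (α to the ester and benzylic) by catalytic ethoxide should equilibrate the cis ester to the more stable trans isomer (base-mediated epimerisation), so C3 is set thermodynamically relative to the untouched C2, and ethoxide in ethanol matches both ethyl esters.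

Step 8
Reactants: 11 the trans diester from step 7
Product: 12 (E)-3-{(2S,3R)-3-(hydroxymethyl)-7-methoxy-2-[3-methoxy-4-(triisopropylsilyloxy)phenyl]-2,3-dihydrobenzofuran-5-yl}prop-2-en-1-ol
Conditions: iBu2AlH (DIBAL-H, 6 equiv), CH2Cl2, −78 → −20 °C; aq. potassium sodium tartrate
Reagents that add atoms: none
Why: Ester reduction with iBu2AlH should take the C3 ester to the primary alcohol and the cinnamate by 1,2-hydride delivery to the allylic alcohol in one operation, leaving the E-alkene, the aryl silyl ether and both stereocentres unchanged.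

Step 9
Reactants: 13 4-hydroxybenzoic acid
Product: 15 4-(tert-butyldimethylsilyloxy)benzoic acid, via silyl ester 14 (not isolated)
Conditions: TBSCl (2.2 equiv), imidazole, DMF, rt; then AcOH–THF–H2O, rt
Reagents that add atoms: tert-butyldimethylsilyl chloride, CC(C)(C)[Si](C)(C)Cl
Why: Silylation of both the phenol and the acid, followed by selective hydrolysis of the much more labile silyl ester, should leave the phenol protected and the acid free.

Step 10
Reactants: 12 the diol from step 8; 15 4-(tert-butyldimethylsilyloxy)benzoic acid (2.4 equiv)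
Product: 16 (E)-3-{(2S,3R)-3-{[4-(tert-butyldimethylsilyloxy)benzoyloxy]methyl}-7-methoxy-2-[3-methoxy-4-(triisopropylsilyloxy)phenyl]-2,3-dihydrobenzofuran-5-yl}prop-2-enyl 4-(tert-butyldimethylsilyloxy)benzoate
Conditions: DCC, DMAP (cat.), CH2Cl2, 0 °C → rt
Reagents that add atoms: none
Why: Steglich esterification acylates both primary alcohols (alkyl and allylic) under neutral conditions that should not ionise the cinnamyl position or touch the silyl ethers.

Step 11
Reactants: 16 the tris-silyl diester from step 10
Product: 17 quiquesetinerviusin A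
Conditions: Bu4NF, AcOH (1:1, 4 equiv), THF, 0 °C → rt
Reagents that add atoms: none
Why: Acetic acid-buffered fluoride cleaves the three aryl silyl ethers (fluoride-mediated desilylation), and at this low basicity the two benzoate esters, the allylic ester and the benzylic C2–O1 bond should survive.

## Compound list

1 | vanillin | COc1cc(C=O)ccc1O | starting material
2 | 3-methoxy-4-(triisopropylsilyloxy)benzaldehyde | COc1cc(C=O)ccc1O[Si](C(C)C)(C(C)C)C(C)C | intermediate
3 | [3-methoxy-4-(triisopropylsilyloxy)phenyl]methanol | COc1cc(CO)ccc1O[Si](C(C)C)(C(C)C)C(C)C | intermediate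
4 | 5-iodovanillin (4-hydroxy-3-iodo-5-methoxybenzaldehyde) | COc1cc(C=O)cc(I)c1O | starting material
5 | 3-iodo-5-methoxy-4-{[3-methoxy-4-(triisopropylsilyloxy)phenyl]methoxy}benzaldehyde | COc1cc(COc2c(OC)cc(C=O)cc2I)ccc1O[Si](C(C)C)(C(C)C)C(C)C | intermediate
6 | ethyl (triphenylphosphoranylidene)acetate | CCOC(=O)C=P(c1ccccc1)(c1ccccc1)c1ccccc1 | starting material
7 | ethyl (E)-3-(3-iodo-5-methoxy-4-{[3-methoxy-4-(triisopropylsilyloxy)phenyl]methoxy}phenyl)prop-2-enoate | COc1cc(COc2c(OC)cc(/C=C/C(=O)OCC)cc2I)ccc1O[Si](C(C)C)(C(C)C)C(C)C | intermediate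
8 | ethyl diazoacetate | CCOC(=O)C=[N+]=[N-] | starting material
9 | ethyl (E)-3-[3-(1-diazo-2-ethoxy-2-oxoethyl)-5-methoxy-4-{[3-methoxy-4-(triisopropylsilyloxy)phenyl]methoxy}phenyl]prop-2-enoate | COc1cc(COc2c(OC)cc(/C=C/C(=O)OCC)cc2C(=[N+]=[N-])C(=O)OCC)ccc1O[Si](C(C)C)(C(C)C)C(C)C | intermediate
10 | ethyl (2S,3R)-5-[(E)-3-ethoxy-3-oxoprop-1-enyl]-7-methoxy-2-[3-methoxy-4-(triisopropylsilyloxy)phenyl]-2,3-dihydrobenzofuran-3-carboxylate (cis) | COc1cc([C@H]2Oc3c(OC)cc(/C=C/C(=O)OCC)cc3[C@H]2C(=O)OCC)ccc1O[Si](C(C)C)(C(C)C)C(C)C | intermediate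
11 | ethyl (2S,3S)-5-[(E)-3-ethoxy-3-oxoprop-1-enyl]-7-methoxy-2-[3-methoxy-4-(triisopropylsilyloxy)phenyl]-2,3-dihydrobenzofuran-3-carboxylate (trans) | COc1cc([C@H]2Oc3c(OC)cc(/C=C/C(=O)OCC)cc3[C@@H]2C(=O)OCC)ccc1O[Si](C(C)C)(C(C)C)C(C)C | intermediate
12 | (E)-3-{(2S,3R)-3-(hydroxymethyl)-7-methoxy-2-[3-methoxy-4-(triisopropylsilyloxy)phenyl]-2,3-dihydrobenzofuran-5-yl}prop-2-en-1-ol | COc1cc([C@H]2Oc3c(OC)cc(/C=C/CO)cc3[C@@H]2CO)ccc1O[Si](C(C)C)(C(C)C)C(C)C | intermediate
13 | 4-hydroxybenzoic acid | OC(=O)c1ccc(O)cc1 | starting material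
14 | tert-butyldimethylsilyl 4-(tert-butyldimethylsilyloxy)benzoate | CC(C)(C)[Si](C)(C)OC(=O)c1ccc(O[Si](C)(C)C(C)(C)C)cc1 | intermediate
15 | 4-(tert-butyldimethylsilyloxy)benzoic acid | OC(=O)c1ccc(O[Si](C)(C)C(C)(C)C)cc1 | intermediate
16 | (E)-3-{(2S,3R)-3-{[4-(tert-butyldimethylsilyloxy)benzoyloxy]methyl}-7-methoxy-2-[3-methoxy-4-(triisopropylsilyloxy)phenyl]-2,3-dihydrobenzofuran-5-yl}prop-2-enyl 4-(tert-butyldimethylsilyloxy)benzoate | COc1cc([C@H]2Oc3c(OC)cc(/C=C/COC(=O)c4ccc(O[Si](C)(C)C(C)(C)C)cc4)cc3[C@@H]2COC(=O)c2ccc(O[Si](C)(C)C(C)(C)C)cc2)ccc1O[Si](C(C)C)(C(C)C)C(C)C | intermediate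
17 | quiquesetinerviusin A | COc1cc([C@H]2Oc3c(OC)cc(/C=C/COC(=O)c4ccc(O)cc4)cc3[C@@H]2COC(=O)c2ccc(O)cc2)ccc1O | target

## Step count and risks

Total step count: 11. Longest linear sequence: 10 steps (vanillin 1 to target 17 through steps 1–8, 10 and 11).

Steps most likely to fail:

1. Step 6. The very electron-rich benzylic C–H may react by a more stepwise hydride transfer, so that the catalyst discriminates poorly between the two enantiotopic hydrogens and the enantiomeric purity at C2 is low. The fallback gives up catalyst control and resolves instead. It sets out from 9: Rh2(OAc)4 in CH2Cl2 at rt should give the stereorandom dihydrobenzofuran diester F2, and NaOEt in EtOH should equilibrate it to the racemic trans diester F3. Preparative chromatography of F3 on a cellulose tris(3,5-dimethylphenylcarbamate) stationary phase then delivers the (2S,3S) enantiomer, and the route is rejoined at 11.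

2. Step 5. Palladium may decompose the diazoacetate or the product (carbene formation and dimerisation) faster than the hindered ortho-alkoxy aryl iodide couples, giving low conversion to the diazo compound. The fallback builds the carbon skeleton first and the diazo group afterwards. It sets out from 7: Negishi-type coupling with the Reformatsky reagent BrZnCH2CO2Et (from ethyl bromoacetate and Zn; Pd(PPh3)4, THF, 50 °C) should give the ethyl arylacetate F1. Regitz diazo transfer to F1 (4-acetamidobenzenesulfonyl azide, DBU, MeCN, 0 °C → rt) then returns to the route at 9.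

3. Step 7. Ethoxide may cleave the aryl silyl ether, or the C3 enolate may expel O1 (β-elimination with ring opening), which would erase the C2 configuration on re-closure. The fallback moves the epimerisation to the aldehyde oxidation level, where a catalytic amine is enough. It sets out from 10: iBu2AlH in CH2Cl2 at −78 °C should give the cis diol F4, and Dess–Martin periodinane (NaHCO3, CH2Cl2) should oxidise both alcohols to the cis dialdehyde F5. Catalytic Et3N in CH2Cl2 at rt should equilibrate the C3 formyl centre to the trans dialdehyde F6. Luche reduction of F6 (NaBH4, CeCl3·7H2O, MeOH, −40 °C) then returns to the route at diol 12.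

## Further compounds

F1 | step 5 | ethyl (E)-3-[3-(2-ethoxy-2-oxoethyl)-5-methoxy-4-{[3-methoxy-4-(triisopropylsilyloxy)phenyl]methoxy}phenyl]prop-2-enoate | COc1cc(COc2c(OC)cc(/C=C/C(=O)OCC)cc2CC(=O)OCC)ccc1O[Si](C(C)C)(C(C)C)C(C)C
F2 | step 6 | ethyl 5-[(E)-3-ethoxy-3-oxoprop-1-enyl]-7-methoxy-2-[3-methoxy-4-(triisopropylsilyloxy)phenyl]-2,3-dihydrobenzofuran-3-carboxylate, stereorandom at C2 and C3 | COc1cc(C2Oc3c(OC)cc(/C=C/C(=O)OCC)cc3C2C(=O)OCC)ccc1O[Si](C(C)C)(C(C)C)C(C)C
F3 | step 6 | racemic trans diester, (2S,3S) and (2R,3R) | COc1cc([C@H]2Oc3c(OC)cc(/C=C/C(=O)OCC)cc3[C@@H]2C(=O)OCC)ccc1O[Si](C(C)C)(C(C)C)C(C)C.COc1cc([C@@H]2Oc3c(OC)cc(/C=C/C(=O)OCC)cc3[C@H]2C(=O)OCC)ccc1O[Si](C(C)C)(C(C)C)C(C)C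
F4 | step 7 | (E)-3-{(2S,3S)-3-(hydroxymethyl)-7-methoxy-2-[3-methoxy-4-(triisopropylsilyloxy)phenyl]-2,3-dihydrobenzofuran-5-yl}prop-2-en-1-ol (cis diol) | COc1cc([C@H]2Oc3c(OC)cc(/C=C/CO)cc3[C@H]2CO)ccc1O[Si](C(C)C)(C(C)C)C(C)C
F5 | step 7 | (2S,3R)-7-methoxy-2-[3-methoxy-4-(triisopropylsilyloxy)phenyl]-5-[(E)-3-oxoprop-1-enyl]-2,3-dihydrobenzofuran-3-carbaldehyde (cis dialdehyde) | COc1cc([C@H]2Oc3c(OC)cc(/C=C/C=O)cc3[C@H]2C=O)ccc1O[Si](C(C)C)(C(C)C)C(C)C
F6 | step 7 | (2S,3S)-7-methoxy-2-[3-methoxy-4-(triisopropylsilyloxy)phenyl]-5-[(E)-3-oxoprop-1-enyl]-2,3-dihydrobenzofuran-3-carbaldehyde (trans dialdehyde) | COc1cc([C@H]2Oc3c(OC)cc(/C=C/C=O)cc3[C@@H]2C=O)ccc1O[Si](C(C)C)(C(C)C)C(C)C
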